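**Retrosynthetic overview**

1. The strategy rests on the single ester carbonyl carbon of the depside: it sits on ring A C1 between the C2 methoxy and the C6 2-oxoheptyl chain and is bonded to the C4 oxygen of ring B. It is disconnected as carbon monoxide, giving a ring A aryl iodide and a ring B phenol.
2. End game: hydrolysis of the dioxolane that masks the side-chain ketone, then hydrogenolysis of the ring B benzyl ester.
3. Ring A iodide 9: 3,5-dimethoxyphenylacetic acid → Weinreb amide → pentyl ketone → dioxolane → iodination ortho to the side chain.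
4. Ring B phenol 17: olivetol → formylation → 4-O-allyl → 2-O-methyl → Pinnick oxidation → benzyl ester → deallylation.
5. Both benzene rings are bought in; no ring of the target is formed in the route (the dioxolane is temporary).

Key step: step 11

Remark on the chemistry: the target has no stereocentre or other stereogenic element, so the SMILES defines one achiral compound and no stereocontrol is needed.

**Route**

Step 1
Reactants: 1 3,5-dimethoxyphenylacetic acid
Product: 3 2-(3,5-dimethoxyphenyl)-N-methoxy-N-methylacetamide, via acyl imidazolide 2 (not isolated)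
Conditions: CDI (1.1 equiv), CH2Cl2, rt, 1 h; then MeNHOMe·HCl (1.2 equiv), rt
Reagents that add atoms: N,O-dimethylhydroxylamine hydrochloride, Cl.CNOC
Why: CDI activation of the acid to the acyl imidazolide followed by aminolysis is a standard Weinreb amide synthesis and should tolerate the electron-rich ring.

Step 2
Reactants: 3 2-(3,5-dimethoxyphenyl)-N-methoxy-N-methylacetamide; 4 1-bromopentane
Product: 7 1-(3,5-dimethoxyphenyl)heptan-2-one, via pentylmagnesium bromide 5 (not isolated), via chelated magnesium hemiaminal 6 (not isolated)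
Conditions: 4, Mg, THF, rt to 40 °C; then 3 (1.5 equiv of 5 relative to 3), THF, 0 °C; 1 M HCl, 0 °C
Reagents that add atoms: none
Why: Weinreb ketone synthesis; the five-membered magnesium chelate 6 should hold the tetrahedral adduct until the acidic quench, so the ketone is not attacked a second time.

Step 3
Reactants: 7 1-(3,5-dimethoxyphenyl)heptan-2-one
Product: 8 2-[(3,5-dimethoxyphenyl)methyl]-2-pentyl-1,3-dioxolane
Conditions: ethylene glycol (5 equiv), p-TsOH·H2O (cat.), toluene, Dean–Stark, reflux
Reagents that add atoms: ethylene glycol, OCCO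
Why: acid-catalysed ketalisation with azeotropic removal of water should convert the unhindered dialkyl-type ketone into its dioxolane.

Step 4
Reactants: 8 2-[(3,5-dimethoxyphenyl)methyl]-2-pentyl-1,3-dioxolane
Product: 9 2-[(2-iodo-3,5-dimethoxyphenyl)methyl]-2-pentyl-1,3-dioxolane
Conditions: NIS (1.05 equiv), MeCN, 0 °C to rt, dark, no acid additive
Reagents that add atoms: N-iodosuccinimide, O=C1CCC(=O)N1I
Why: electrophilic aromatic iodination of a 1,3-dimethoxyarene should go para to one methoxy and ortho to the other (next to the side chain) in preference to the crowded position between the two methoxy groups, and the acid-free conditions should spare the ketal.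

Step 5
Reactants: 10 olivetol (5-pentylbenzene-1,3-diol)
Product: 12 2,4-dihydroxy-6-pentylbenzaldehyde, via aryl iminium chloride 11 (not isolated)
Conditions: POCl3 (1.2 equiv), DMF, 0 °C to rt; then ice/H2O, aq NaOH to pH 6, 50 °C
Reagents that add atoms: N,N-dimethylformamide, CN(C)C=O; water, O
Why: Vilsmeier–Haack formylation of a 5-alkylresorcinol should occur para to one hydroxyl and ortho to the other, as in the orcinol to orcylaldehyde conversion, and hydrolysis of iminium 11 releases the aldehyde.

Step 6
Reactants: 12 2,4-dihydroxy-6-pentylbenzaldehyde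
Product: 13 2-hydroxy-6-pentyl-4-(prop-2-en-1-yloxy)benzaldehyde
Conditions: allyl bromide (1.05 equiv), K2CO3 (1.1 equiv), acetone, rt
Reagents that add atoms: allyl bromide, C=CCBr
Why: Williamson etherification should be selective for the more acidic, non-chelated 4-hydroxyl, because the 2-hydroxyl is hydrogen-bonded to the aldehyde.

Step 7
Reactants: 13 2-hydroxy-6-pentyl-4-(prop-2-en-1-yloxy)benzaldehyde
Product: 14 2-methoxy-6-pentyl-4-(prop-2-en-1-yloxy)benzaldehyde
Conditions: MeI (3 equiv), K2CO3 (2 equiv), DMF, 50 °C
Reagents that add atoms: iodomethane, CI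
Why: Williamson methylation under more forcing conditions should alkylate the remaining chelated phenol, well below the temperature of an aryl allyl ether Claisen rearrangement.

Step 8
Reactants: 14 2-methoxy-6-pentyl-4-(prop-2-en-1-yloxy)benzaldehyde
Product: 15 2-methoxy-6-pentyl-4-(prop-2-en-1-yloxy)benzoic acid
Conditions: NaClO2, NaH2PO4, 2-methyl-2-butene (excess), t-BuOH/THF/H2O, 0 °C to rt
Reagents that add atoms: sodium chlorite, [Na+].[O-]Cl=O
Why: Pinnick oxidation should convert the hindered, electron-rich aldehyde into the acid, with the alkene scavenger removing hypochlorous acid before it can chlorinate the ring or the allyl group.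

Step 9
Reactants: 15 2-methoxy-6-pentyl-4-(prop-2-en-1-yloxy)benzoic acid
Product: 16 benzyl 2-methoxy-6-pentyl-4-(prop-2-en-1-yloxy)benzoate
Conditions: BnBr (1.2 equiv), K2CO3 (1.5 equiv), DMF, rt
Reagents that add atoms: benzyl bromide, BrCc1ccccc1
Why: O-alkylation of the carboxylate (SN2 at the benzylic carbon) avoids acyl substitution at the di-ortho-substituted carboxyl and should therefore be insensitive to its steric hindrance.

Step 10
Reactants: 16 benzyl 2-methoxy-6-pentyl-4-(prop-2-en-1-yloxy)benzoate
Product: 17 benzyl 4-hydroxy-2-methoxy-6-pentylbenzoate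
Conditions: Pd(PPh3)4 (3 mol%), morpholine (5 equiv), THF, rt
Reagents that add atoms: none
Why: Tsuji–Trost deallylation via a π-allylpalladium species trapped by morpholine should free the phenol without touching the benzyl ester or the methyl ether.

Step 11
Reactants: 9 2-[(2-iodo-3,5-dimethoxyphenyl)methyl]-2-pentyl-1,3-dioxolane; 17 benzyl 4-hydroxy-2-methoxy-6-pentylbenzoate; 18 carbon monoxide
Product: 19 benzyl 4-({2,4-dimethoxy-6-[(2-pentyl-1,3-dioxolan-2-yl)methyl]benzoyl}oxy)-2-methoxy-6-pentylbenzoate
Conditions: Pd(OAc)2 (5 mol%), Xantphos (7.5 mol%), Et3N (3 equiv), CO (5 bar), 17 (1.2 equiv), 4 Å MS, toluene, 90 °C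
Reagents that add atoms: none
Why: Pd(0)/Xantphos should add oxidatively to the C–I bond of 9, CO should insert into the aryl–Pd bond to give an aroylpalladium iodide, and the triethylammonium phenoxide of 17 should displace iodide and leave by C–O reductive elimination, so that the aryl–C(=O) and C(=O)–OAr bonds form in one operation. The closest known reaction type is the palladium-catalysed aryloxycarbonylation (Heck-type carbonylation) of aryl iodides with phenols. No ring is closed and no stereocentre is created. The step needs chemoselectivity for capture of the acylpalladium by the external phenoxide: the dioxolane removes the enolisable ketone oxygen that could otherwise close onto the acyl group to give an isocoumarin, and CO pressure together with the wide-bite-angle ligand favours insertion over direct diaryl ether formation. Phenol 17 is acidified by its para ester group, so triethylamine suffices and the benzyl ester, the ketal and the aryl ester product are not exposed to strong base. The two ortho substituents slow oxidative addition but favour CO insertion, which is why an iodide, dry conditions and 90 °C are chosen.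

Step 12
Reactants: 19 benzyl 4-({2,4-dimethoxy-6-[(2-pentyl-1,3-dioxolan-2-yl)methyl]benzoyl}oxy)-2-methoxy-6-pentylbenzoate
Product: 20 benzyl 4-{[2,4-dimethoxy-6-(2-oxoheptyl)benzoyl]oxy}-2-methoxy-6-pentylbenzoate
Conditions: 1 M aq HCl/THF (1:4), rt, stopped at full conversion; NaHCO3 work-up kept cold and brief
Reagents that add atoms: water, O
Why: acid-catalysed ketal hydrolysis through the oxocarbenium ion should release the ketone at room temperature, conditions under which the hindered aryl ester and the benzyl ester are stable.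

Step 13
Reactants: 20 benzyl 4-{[2,4-dimethoxy-6-(2-oxoheptyl)benzoyl]oxy}-2-methoxy-6-pentylbenzoate
Product: 21 4-{[2,4-dimethoxy-6-(2-oxoheptyl)benzoyl]oxy}-2-methoxy-6-pentylbenzoic acid (target)
Conditions: H2 (1 atm), 10% Pd/C, EtOAc, rt
Reagents that add atoms: none
Why: catalytic hydrogenolysis should cleave only the benzylic C–O bond of the benzyl ester under neutral conditions, leaving the aliphatic ketone and the depside ester intact.

**Compound list**

1 | 3,5-dimethoxyphenylacetic acid | COc1cc(CC(=O)O)cc(OC)c1 | starting material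
2 | 2-(3,5-dimethoxyphenyl)-1-(1H-imidazol-1-yl)ethan-1-one | COc1cc(CC(=O)n2ccnc2)cc(OC)c1 | intermediate (not isolated)
3 | 2-(3,5-dimethoxyphenyl)-N-methoxy-N-methylacetamide | COc1cc(CC(=O)N(C)OC)cc(OC)c1 | intermediate
4 | 1-bromopentane | CCCCCBr | starting material
5 | pentylmagnesium bromide | CCCCC[Mg]Br | intermediate (not isolated)
6 | bromomagnesium alkoxide of 1-(3,5-dimethoxyphenyl)-2-[methoxy(methyl)amino]heptan-2-ol (chelated hemiaminal) | CCCCCC(Cc1cc(OC)cc(OC)c1)(O[Mg]Br)N(C)OC | intermediate (not isolated)
7 | 1-(3,5-dimethoxyphenyl)heptan-2-one | CCCCCC(=O)Cc1cc(OC)cc(OC)c1 | intermediate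
8 | 2-[(3,5-dimethoxyphenyl)methyl]-2-pentyl-1,3-dioxolane | CCCCCC1(Cc2cc(OC)cc(OC)c2)OCCO1 | intermediate
9 | 2-[(2-iodo-3,5-dimethoxyphenyl)methyl]-2-pentyl-1,3-dioxolane | CCCCCC1(Cc2cc(OC)cc(OC)c2I)OCCO1 | intermediate
10 | olivetol (5-pentylbenzene-1,3-diol) | CCCCCc1cc(O)cc(O)c1 | starting material
11 | [(2,4-dihydroxy-6-pentylphenyl)methylidene]dimethyliminium chloride | CCCCCc1cc(O)cc(O)c1C=[N+](C)C.[Cl-] | intermediate (not isolated)
12 | 2,4-dihydroxy-6-pentylbenzaldehyde | CCCCCc1cc(O)cc(O)c1C=O | intermediate
13 | 2-hydroxy-6-pentyl-4-(prop-2-en-1-yloxy)benzaldehyde | CCCCCc1cc(OCC=C)cc(O)c1C=O | intermediate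
14 | 2-methoxy-6-pentyl-4-(prop-2-en-1-yloxy)benzaldehyde | CCCCCc1cc(OCC=C)cc(OC)c1C=O | intermediate
15 | 2-methoxy-6-pentyl-4-(prop-2-en-1-yloxy)benzoic acid | CCCCCc1cc(OCC=C)cc(OC)c1C(=O)O | intermediate
16 | benzyl 2-methoxy-6-pentyl-4-(prop-2-en-1-yloxy)benzoate | CCCCCc1cc(OCC=C)cc(OC)c1C(=O)OCc1ccccc1 | intermediate
17 | benzyl 4-hydroxy-2-methoxy-6-pentylbenzoate | CCCCCc1cc(O)cc(OC)c1C(=O)OCc1ccccc1 | intermediate
18 | carbon monoxide | [C-]#[O+] | starting material
19 | benzyl 4-({2,4-dimethoxy-6-[(2-pentyl-1,3-dioxolan-2-yl)methyl]benzoyl}oxy)-2-methoxy-6-pentylbenzoate | CCCCCC1(Cc2cc(OC)cc(OC)c2C(=O)Oc2cc(CCCCC)c(C(=O)OCc3ccccc3)c(OC)c2)OCCO1 | intermediate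
20 | benzyl 4-{[2,4-dimethoxy-6-(2-oxoheptyl)benzoyl]oxy}-2-methoxy-6-pentylbenzoate | CCCCCC(=O)Cc1cc(OC)cc(OC)c1C(=O)Oc1cc(CCCCC)c(C(=O)OCc2ccccc2)c(OC)c1 | intermediate
21 | 4-{[2,4-dimethoxy-6-(2-oxoheptyl)benzoyl]oxy}-2-methoxy-6-pentylbenzoic acid | CCCCCC(=O)Cc1cc(OC)cc(OC)c1C(=O)Oc1cc(CCCCC)c(C(=O)O)c(OC)c1 | target

**Step count**

Total: 13 steps (ring A branch steps 1–4, ring B branch steps 5–10, then steps 11–13).
Longest linear sequence: 9 steps (olivetol 10 to target 21, steps 5–13).

**Steps most likely to fail**

1. Step 11. Oxidative addition and phenoxide capture at the electron-rich, doubly ortho-substituted ring may be slow, so that protodeiodination, hydrolysis of the acylpalladium by traces of water, or direct C–O coupling compete with ester formation. The fallback sets out from iodide 9 and builds the same carbonyl in two stages. Iodine–lithium exchange (n-BuLi, THF, −78 °C) should give {2,4-dimethoxy-6-[(2-pentyl-1,3-dioxolan-2-yl)methyl]phenyl}lithium F1. Quenching with CO2 and bringing the cold mixture to pH 4 with dilute HCl should give 2,4-dimethoxy-6-[(2-pentyl-1,3-dioxolan-2-yl)methyl]benzoic acid F2. Steglich esterification of F2 with phenol 17 (DCC, DMAP, CH2Cl2, rt) rejoins the route at compound 19.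

2. Step 12. Once the ketone is free, acid-promoted enolisation toward the aryl ring can let the enol oxygen attack the neighbouring aryl ester, closing an isocoumarin with loss of the ring B phenol before the ketal is fully hydrolysed. The fallback sets out from ketone 7 and uses an acyclic ketal that hydrolyses under near-neutral conditions. Trimethyl orthoformate/MeOH with catalytic CSA at rt should give 1-(2,2-dimethoxyheptyl)-3,5-dimethoxybenzene F3. NIS in MeCN should give 1-(2,2-dimethoxyheptyl)-2-iodo-3,5-dimethoxybenzene F4. Carbonylative coupling of F4 with 17 and 18 under the step 11 conditions should give benzyl 4-{[2-(2,2-dimethoxyheptyl)-4,6-dimethoxybenzoyl]oxy}-2-methoxy-6-pentylbenzoate F5. Hydrolysis of F5 with PPTS in wet acetone at rt rejoins the route at compound 20.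

3. Step 2. The Grignard reagent may deprotonate the doubly activated benzylic α-CH2 of the Weinreb amide instead of adding, returning amide 3 on work-up. The fallback sets out from acid 1. Oxalyl chloride with catalytic DMF in CH2Cl2 should give (3,5-dimethoxyphenyl)acetyl chloride F6. Iron-catalysed acylation of pentylmagnesium bromide 5 with F6 (Fe(acac)3 3 mol%, THF, −78 °C), which is fast enough to outrun enolisation, rejoins the route at compound 7.

**Further compounds**

F1 | step 11 | {2,4-dimethoxy-6-[(2-pentyl-1,3-dioxolan-2-yl)methyl]phenyl}lithium | CCCCCC1(Cc2cc(OC)cc(OC)c2[Li])OCCO1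
F2 | step 11 | 2,4-dimethoxy-6-[(2-pentyl-1,3-dioxolan-2-yl)methyl]benzoic acid | CCCCCC1(Cc2cc(OC)cc(OC)c2C(=O)O)OCCO1
F3 | step 12 | 1-(2,2-dimethoxyheptyl)-3,5-dimethoxybenzene | CCCCCC(OC)(OC)Cc1cc(OC)cc(OC)c1
F4 | step 12 | 1-(2,2-dimethoxyheptyl)-2-iodo-3,5-dimethoxybenzene | CCCCCC(OC)(OC)Cc1cc(OC)cc(OC)c1I
F5 | step 12 | benzyl 4-{[2-(2,2-dimethoxyheptyl)-4,6-dimethoxybenzoyl]oxy}-2-methoxy-6-pentylbenzoate | CCCCCC(OC)(OC)Cc1cc(OC)cc(OC)c1C(=O)Oc1cc(CCCCC)c(C(=O)OCc2ccccc2)c(OC)c1
F6 | step 2 | (3,5-dimethoxyphenyl)acetyl chloride | COc1cc(CC(=O)Cl)cc(OC)c1
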